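The runs stem from a simulated flask with made-up constants; noise was put on by code.

Counted in minutes, the north run gives the two times that matter for G: how long L takes to become G, and how long G lasts once made.

| flask | L | J | G | time |
|---|---|---|---|---|
| south-east | 0.0500 M | 0.0600 M |  |  |
| north-west | 0.0200 M | 0.0300 M |  |  |
| east | 0.150 M | 0.0600 M |  |  |
| north | 0.0500 M | 0.180 M |  |  |
| west | 0.0500 M | 0.0600 M | 0.0250 M | 170 min |

- south-east run (time / min: [G] / M): 21: 0.0066; 42: 0.0117; 64: 0.0139; 85: 0.0153; 110: 0.0181; 130: 0.0202; 150: 0.0213; 170: 0.0202
- north-west run (time / min: [G] / M): 21: 9 × 10⁻⁴; 42: 0.0035; 64: 0.0047; 85: 0.0044; 110: 0.0063; 130: 0.0046; 150: 0.0075; 170: 0.0081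
- east run (time / min: [G] / M): 21: 0.0192; 42: 0.0281; 64: 0.0290; 85: 0.0315; 110: 0.0342; 130: 0.0335; 150: 0.0334; 170: 0.0346
- north run (time / min: [G] / M): 21: 0.0163; 42: 0.0203; 64: 0.0194; 85: 0.0171; 110: 0.0155; 130: 0.0114; 150: 0.0105; 170: 0.0097

(standard deviation of a reading: 8 × 10⁻⁴ M)

- Overall: L + J -> G.
- Constant volume, constant temperature.
- "The second partner" is J.
- An order is taken over about fifteen percent of the charge, up and down.
- A share of G counts the G that was charged too.

1. reaction order in [J] at the outset, round the charge of the south-east run, defined at two percent of the L turned into G
2. reaction order in [L] at the outset, round the charge of the south-east run, defined at two percent of the L turned into G (one fixed amount of G, the same in the runs compared)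
3. G in the west run at 170 min, as a share of the L charged
4. which of these the readings show (the substrate pairs with itself / the second partner is lost by itself / the product binds the second partner / the product reacts on with the second partner)

In the north run G reaches 0.0163 M at 21 min. The L charged divided by that early pace gives 64.4 min, with J taken near its charge of 0.180 M. From 42 min to 170 min G falls from 0.0203 M to 0.0097 M, which, read as a decay, is a lifetime of 173 min. In the east run, with less J and more L charged, the readings of G do not fall: 0.0315 M at 85 min, 0.0346 M at 170 min. So I take G to be lost with J.

Both steps then need J, and J drops out once each time is put on its own J. Late in the north run I take J as the charge less the L charged, about 0.130 M. This gives s, the rough reading of how many times faster L turns to G than G is lost at equal J and equal amounts (a selectivity factor): 1.94. At any moment, making over loss is s·L/G, with L the substrate and G the product then present. I reckon it here with the L charged: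

| Flask, moment | L charged | G present | s·L/G |
|---|---|---|---|
| south-east, two percent turned | 0.0500 M | 0.00100 M | 97.2 |
| west, start | 0.0500 M | 0.0250 M | 3.89 |

So I expect both orders near one, and west G to climb above its charged 50.0 % of L.

The forecast gives 1.02 in J, 1.04 in L, 67 %, and the product reacts on with the second partner. Its ground is that “Excess J is therefore consuming G”. Its share stands above the charged share.

The flask gives 1.0, 1.0, 71.7 %, and the product reacts on with the second partner, so the forecast held.

    L + J → G (0.1638 M⁻¹ min⁻¹)
    L + J → Z (0.08760 M⁻¹ min⁻¹)
    G + J → Z (0.07560 M⁻¹ min⁻¹)

In the south-east run, where s·L/G stood near 97.2, the order in L is not due to G + J to Z: taking that step away leaves it at 1.0 against 1.0. The west run, starting near 3.89, proves the loss: without that step it reaches 99.6 % in place of 71.7 %, a cost of 28 percentage points.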